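**Impossible G.** A flask cannot hold G that its slow stage has had no time to make. So the count to make here is turnovers.

| flask | E | D | temperature | remark | time |
|---|---|---|---|---|---|
| north | 0.040 M | 3 equiv | 58 °C | run made earlier |  |
| south | 0.16 M | 3 equiv | 85 °C | run made earlier |  |
| delta | 0.080 M | 3.00 equiv | 95 °C |  | 2.0 min |
| beta | 0.080 M | 3.00 equiv |  | at 45 °C until 80 s, from then on at 95 °C | 2.0 min |
| zeta | 0.080 M | 3.00 equiv | 45 °C |  | 2.0 min |
| eta | 0.080 M | 3.00 equiv | 70 °C |  | 2.0 min |

- north (time / min: G / %, Z / %): 2.00: 3, 3; 4.00: 13, 2; 5.00: 15, 3; 8.00: 22, 7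
- south (time / s: G / %, Z / %): 15.0: 17, 2; 20.0: 16, 9; 50.0: 21, 15; 120: 27, 18

(standard deviation of a reading: 2 percentage points)

- percentages count the E that a species holds: one X counts as two
- the earlier runs were read with a standard deviation of 2 percentage points

1. the best flask by share of G in all that became G or Z or X; "all alike" if 1.5 percentage points covers them all (delta / beta / zeta / eta / all alike)
2. share of G in all that became G or Z or X, delta
3. share of G in all that became G or Z or X, beta
4. share of G in all that became G or Z or X, zeta
5. share of G in all that became G or Z or X, eta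

**South clock.** In the south run G plus Z reaches 45.0% at 120 s and passes half of that at 20.0 s. Taken as a pseudo-first-order rise, that gives a constant of 0.0347 s⁻¹. But the last reading may not be the end of the rise, and E and X were not read. This reckoning takes it as the end and counts the remaining 55.0% as X.

**North clock.** The north run, on the same ceiling, gives 0.00215 s⁻¹. But the south run differs in concentration as well as temperature. So two clocks are kept, both carried logarithmically in temperature, also beyond the two runs. The plain clock gives temperature the whole ratio. The scaled clock makes the constant proportional to concentration, which leaves a factor of 4.02 between the two temperatures.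

**Counting turnovers.** Zeta gets 0.0679 on the plain clock and 0.265 on the scaled one. Beta gets 3.92 and 1.34. Turnovers are the constant at each temperature multiplied by the time spent there, summed over the temperatures. Eta gets 0.960 on the scaled clock.

**Zeta's ceiling.** On both clocks zeta reckons below one turnover. But a cool flask may favour G over Z. If every turnover on the scaled clock gave G, and X stood as reckoned, the share in zeta comes to 16.0%. This reckoning takes a finished flask to read like the last south reading, G 27%, and scales that by the part of the rise made, so beta on the scaled clock gives 22.6%. Eta gets 20.1% the same way, above zeta's figure. Delta, at 3.48 turnovers on the scaled clock, gets 26.5%. But beta's plain count is higher than that. So this reckoning puts zeta last and does not split beta from delta.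

**The forecast.** It differs on zeta. It names zeta, with zeta at 38% (20% to 70%), eta 30%, beta 25% and delta 15%. Its ground: “The cool flask keeps nearly all its G, but X still competes, so zeta is likely best”.

**The flasks.** Beta comes out highest at 31.4%, then delta 24.4%, eta 22.7% and zeta 8.04%.

    E + D → Q (k = 0.810 M⁻¹ s⁻¹, Ea = 41.0 kJ mol⁻¹)
    D + Q ⇌ J (K = 1.40 M⁻¹, k = 0.0310 M⁻¹ s⁻¹, Ea = 65.0 kJ mol⁻¹, ΔH = 45.0 kJ mol⁻¹)
    D + Q → G (k = 0.0350 M⁻¹ s⁻¹, Ea = 77.0 kJ mol⁻¹)
    J → Z (k = 0.0380 s⁻¹, Ea = 89.0 kJ mol⁻¹)
    E + Q → X (k = 3.00 M⁻¹ s⁻¹, Ea = 55.0 kJ mol⁻¹)
    (constants at 70 °C)

**Neighbour flask.** Zeta at 2.00 min holds Q 46.6% beside G 4.11%. Beta ends with Q 5.91% and J 0.403%. Its turnovers, the logarithm of what entered the slow stage over what still stands in it, are 2.14, between 1.34 and 3.92. The neighbour is beta with 1.80 equiv of D. A clock proportional to D gives it 1.28. It ends with Q 12.2% and J 0.379%, which makes 1.09 turnovers and a share of G of 17.9%.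

The numbers in the tables are calculated from invented constants; noise was put on by code.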